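Early times are where I start: in autumn the readings below show double product rising and then stalling, and the question is what that stall is worth in four new flasks.

| setting | dawn | dusk | autumn | beta | zeta | epsilon | delta |
|---|---|---|---|---|---|---|---|
| substrate | 0.10 M | 0.10 M | 0.15 M | 0.10 M | 0.10 M | 0.10 M | 0.10 M |
| partner | 0.048 M | 0.19 M | 0.095 M | 0.0950 M | 0.0950 M | 0.0950 M | 0.0950 M |
| temperature | 20 °C | 48 °C | 20 °C | 40 °C | 55 °C | 25 °C | 70 °C |
| remark | run made earlier | run made earlier | run made earlier |  |  |  |  |
| time |  |  |  | 40 h | 40 h | 40 h | 40 h |

- dawn (time / h: double product / %, tris adduct / %): 8.00: 0.2, 0; 15.0: 1.0, 0.7; 30.0: 1.1, 0; 60.0: 2.8, 0.3; 120: 4.2, 0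
- dusk (time / h: double product / %, tris adduct / %): 3.00: 4.9, 0.6; 6.00: 6.5, 2.4; 12.0: 7.4, 4.4; 20.0: 4.9, 7.7; 40.0: 3.5, 12.2
- autumn (time / h: double product / %, tris adduct / %): 10.0: 2.6, 0; 25.0: 4.0, 0; 60.0: 7.0, 0; 72.0: 6.5, 0.4; 120: 6.8, 0.7

(readings scatter by 0.5 percentage points)

- in percentages every species weighs as the substrate in it: one side product counts as two
- the numbers in the tables scatter with a standard deviation of 0.5 percentage points

1. the best flask by share of double product in all that became double product or tris adduct or side product; "all alike" if 1.5 percentage points covers them all (beta / zeta / epsilon / delta / all alike)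
2. share of double product in all that became double product or tris adduct or side product, beta
3. share of double product in all that became double product or tris adduct or side product, zeta
4. share of double product in all that became double product or tris adduct or side product, epsilon
5. share of double product in all that became double product or tris adduct or side product, delta

In autumn, at 20 °C, double product stands at 2.60 % of the substrate charged after 10.0 h, while double product plus tris adduct end at 7.50 %, so the early pace would reach that end in a filling time of 28.8 h.

How high the end lies I read from the partner ration, the last double product plus tris adduct reckoned on the partner charged instead of on the substrate. It reads 0.118 in autumn, 0.0875 in dawn and 0.0826 in dusk, with a mean of 0.0962.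

Epsilon charges 0.950 of partner per substrate, and I borrow the autumn clock for it, so 40 h gives a filled part of 0.750 and double product plus tris adduct of 0.0685. With autumn's split, double product is 0.0621. If substrate is spent on the same clock and every bit of it lands in the counted products, the share (the selectivity) is 8.28 %. That spending is my weak link, and substrate spent more slowly raises the share, so I hold this figure as the low side. Dusk ends with tris adduct above double product. I rank epsilon, the coolest flask, first.

The forecast names epsilon, with 6 % for beta, 2.4 % for zeta, 7.5 % for epsilon, a little below my figure, and 0.3 % for delta, on the ground “Cool is best”.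

The flasks give 9.59 % for beta, 2.71 % for zeta, 21.6 % for epsilon and 0.326 % for delta, so epsilon leads.

    substrate + partner → single product (k = 0.440 /M/h, Ea = 58.0 kJ/mol)
    partner + single product → double product (k = 0.834 /M/h, Ea = 52.0 kJ/mol)
    partner + double product → tris adduct (k = 0.180 /M/h, Ea = 82.0 kJ/mol)
    single product → decomposed reagent (k = 0.0179 /h, Ea = 108 kJ/mol)
    substrate + single product → side product (k = 0.497 /M/h, Ea = 83.0 kJ/mol)
    partner ⇌ dormant form (K = 1.90, k = 0.129 /h, Ea = 86.0 kJ/mol, ΔH = 9.00 kJ/mol)
    (constants at 25 °C)

In epsilon the counted products come to 33.6 % of the charge, less than my filled part, and the ration at 40.0 h is 0.0834, while the neighbour with 4.00 times the partner shows 0.144 and a share of 49.0 %. Single product in epsilon is made 1.19 times as fast as it is used up at 8.26 h, but 0.780 times at 40.0 h. Its stock goes from 11.4 % at 10.0 h to 8.08 % at 40.0 h.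

The runs are simulated with made-up constants, noise included.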